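**Plan**
- Retrosynthesis: the aryl ether bond of the pyran ring (ring oxygen O1 to benzene carbon C8a) is cut first, giving open quinone 13. In 13 the benzene ring is a 1,4-benzoquinone and the formyl carbon a CH2OH group.
- Feature used: on the benzene ring O1 (on C8a) and the C6 hydroxyl are para, and C5, between C4a and C6, carries the formyl carbon. The target plus water is therefore an isomer of hydroxymethyl quinone 13, and no external redox reagent is needed to close it.
- Further cuts: quinone back to its dimethyl ether; the ArCH2–CH2 bond (B-alkyl Suzuki) to iodoarene 9 and (R)-geranyllinalool 4; 4 back to geranylgeraniol.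
- Forward order: side chain (steps 1–3), arene (step 4), coupling (step 5), reduction and oxidative demethylation (steps 6–7). In step 8 the pyran ring closes and the benzene ring is re-formed in one acid-catalysed operation.
- Stereochemistry: the single stereocentre (R) comes from a Sharpless epoxidation with D-(−)-diethyl tartrate; its C–O bond is never broken afterwards. The E alkenes come from geranylgeraniol.

Key step: step 8

Assumption: all-E geranylgeraniol (1) and 2,5-dimethoxy-4-methylbenzaldehyde (5) are taken as purchasable; 5 is otherwise one Vilsmeier formylation from 2,5-dimethoxytoluene.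

**Step 1**
Reactants: 1 (2E,6E,10E)-geranylgeraniol
Product: 2 (2R,3R)-2,3-epoxygeranylgeraniol
Conditions: Ti(OiPr)4 (10 mol%), D-(−)-diethyl tartrate (12 mol%), t-BuOOH, 4 Å MS, CH2Cl2, −20 °C
Reagents that add atoms: tert-butyl hydroperoxide, CC(C)(C)OO
Why: Sharpless asymmetric epoxidation, in which the allylic hydroxyl binds the titanium tartrate so that only the 2,3-alkene reacts, and the D-(−)-tartrate should deliver oxygen to the face that gives (2R,3R), fixing the later carbinol configuration.

**Step 2**
Reactants: 2 (2R,3R)-2,3-epoxygeranylgeraniol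
Product: 3 (2S,3R)-2-(iodomethyl)-3-methyl-3-[(3E,7E)-4,8,12-trimethyltrideca-3,7,11-trien-1-yl]oxirane
Conditions: I2, PPh3, imidazole, CH2Cl2, 0 °C
Reagents that add atoms: iodine, II
Why: Appel-type iodination of the primary alcohol under imidazole-buffered conditions should leave the epoxide and the trisubstituted alkenes untouched (the descriptor at C2 changes only because of CIP priorities).

**Step 3**
Reactants: 3 (2S,3R)-epoxy iodide
Product: 4 (3R,6E,10E)-3,7,11,15-tetramethylhexadeca-1,6,10,14-tetraen-3-ol [(R)-geranyllinalool]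
Conditions: Zn dust, EtOH, 70 °C
Reagents that add atoms: none
Why: Reductive opening of a 2,3-epoxy iodide (zinc insertion into C–I, then β-elimination) cleaves only the C2–O bond, so the intact C3–O bond carries the 3R configuration into the tertiary allylic alcohol.

**Step 4**
Reactants: 5 2,5-dimethoxy-4-methylbenzaldehyde
Product: 9 2-iodo-3,6-dimethoxy-4-methylbenzaldehyde, via lithium amino alkoxide 6 (not isolated), via ortho-lithiated amino alkoxide 7 (not isolated), via iodinated amino alkoxide 8 (not isolated)
Conditions: LiN(Me)CH2CH2NMe2 (from MeNHCH2CH2NMe2 and n-BuLi), THF, −20 °C; n-BuLi, −20 °C; I2, −78 °C to rt; aq NH4Cl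
Reagents that add atoms: iodine, II
Why: Comins directed ortho-metalation, in which the in situ α-amino alkoxide masks the aldehyde and directs lithiation to the one ring CH flanked by it and the 5-methoxy group, with iodine quench and aqueous work-up returning the aldehyde.

**Step 5**
Reactants: 4 (R)-geranyllinalool; 9 2-iodo-3,6-dimethoxy-4-methylbenzaldehyde
Product: 11 2-[(3R,6E,10E)-3-hydroxy-3,7,11,15-tetramethylhexadeca-6,10,14-trien-1-yl]-3,6-dimethoxy-4-methylbenzaldehyde, via B-alkyl-9-BBN 10 (not isolated)
Conditions: 9-BBN dimer, THF, 0 °C to rt; then 9, Pd(OAc)2 (5 mol%), SPhos (10 mol%), K3PO4 (aq), THF, 60 °C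
Reagents that add atoms: none
Why: 9-BBN should hydroborate only the monosubstituted vinyl group (anti-Markovnikov), and B-alkyl Suzuki–Miyaura coupling with a bulky biaryl phosphine tolerates the doubly ortho-substituted iodide, the free tertiary alcohol and the aldehyde without touching the stereocentre.

**Step 6**
Reactants: 11 the coupled aldehyde
Product: 12 (3R,6E,10E)-1-[2-(hydroxymethyl)-3,6-dimethoxy-5-methylphenyl]-3,7,11,15-tetramethylhexadeca-6,10,14-trien-3-ol
Conditions: NaBH4, MeOH–THF, 0 °C
Reagents that add atoms: none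
Why: Borohydride reduction of the aryl aldehyde is chemoselective and sets the benzylic carbon at the alcohol level that the key step later re-oxidises internally.

**Step 7**
Reactants: 12 the dimethoxy diol
Product: 13 2-(hydroxymethyl)-3-[(3R,6E,10E)-3-hydroxy-3,7,11,15-tetramethylhexadeca-6,10,14-trien-1-yl]-5-methylcyclohexa-2,5-diene-1,4-dione
Conditions: (NH4)2Ce(NO3)6 (2.5 equiv), MeCN–H2O, 0 °C, short contact time
Reagents that add atoms: water, O
Why: Oxidative demethylation of a 1,4-dimethoxyarene by tetravalent cerium is standard for polyprenyl quinones because the arene is oxidised far more easily than trisubstituted alkenes, and the aqueous medium should return any cyclic ketal to the open quinone.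

**Step 8**
Reactants: 13 the hydroxymethyl quinone
Product: 17 (2R)-5-formyl-δ-tocotrienol, via cyclic hemiketal 14 (not isolated), via chromanoxylium ion 15 (not isolated), via hydroxymethylidene quinone methide 16 (not isolated)
Conditions: (+)-camphor-10-sulfonic acid (20 mol%), 4 Å MS, CH2Cl2, 0 °C to rt, argon, dark
Reagents that add atoms: none
Why: Proposed new method: under mild acid the tertiary hydroxyl should add to the only quinone carbonyl it can reach through a six-membered ring (6-exo-trig hemiketalisation at the carbon between the methyl-bearing and chain-bearing ring carbons), the hemiketal hydroxyl should ionise to chromanoxylium ion 15, and loss of a proton from the adjacent CH2OH carbon should give quinone methide 16, which is the enol of the salicylaldehyde and tautomerises to aromatic 17. The closest known reaction type is the acid-induced cyclisation of tocopherylquinones through 8a-hydroxytocopherones and chromanoxylium ions to ortho-quinone methides, together with the isomerisation of hydroxymethylquinones to formylhydroquinones. The pyran ring closes by O-to-ring-carbon bond formation and the benzene ring is regenerated by the 1,4-elimination and enol-to-aldehyde tautomerisation, so the quinone is reduced and the carbinol oxidised with no external redox reagent. No new stereocentre remains (the hemiketal carbon of 14 becomes planar again), and the quaternary centre keeps its R configuration because its own C–O bond is never broken. The step needs hemiketalisation and elimination to outrun vinylogous enolisation of the open quinone and cationic reactions of the alkenes; six-ring intramolecular delivery, a dry medium and a weak acid at low temperature should secure this. Only the hydroxymethyl carbon can lose a proton to give a Kekulé quinone methide, which fixes where the aldehyde appears.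

**Compound list**
1 | (2E,6E,10E)-3,7,11,15-tetramethylhexadeca-2,6,10,14-tetraen-1-ol (geranylgeraniol) | CC(C)=CCC/C(C)=C/CC/C(C)=C/CC/C(C)=C/CO | starting material
2 | [(2R,3R)-3-methyl-3-[(3E,7E)-4,8,12-trimethyltrideca-3,7,11-trien-1-yl]oxiran-2-yl]methanol | CC(C)=CCC/C(C)=C/CC/C(C)=C/CC[C@@]1(C)O[C@@H]1CO | intermediate
3 | (2S,3R)-2-(iodomethyl)-3-methyl-3-[(3E,7E)-4,8,12-trimethyltrideca-3,7,11-trien-1-yl]oxirane | CC(C)=CCC/C(C)=C/CC/C(C)=C/CC[C@@]1(C)O[C@@H]1CI | intermediate
4 | (3R,6E,10E)-3,7,11,15-tetramethylhexadeca-1,6,10,14-tetraen-3-ol | CC(C)=CCC/C(C)=C/CC/C(C)=C/CC[C@@](C)(O)C=C | intermediate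
5 | 2,5-dimethoxy-4-methylbenzaldehyde | COc1cc(C)c(OC)cc1C=O | starting material
6 | lithium (2,5-dimethoxy-4-methylphenyl){[2-(dimethylamino)ethyl](methyl)amino}methanolate | [Li]OC(N(C)CCN(C)C)c1cc(OC)c(C)cc1OC | intermediate
7 | 6-lithio derivative of 6 (lithium on the ring carbon between the carbinolamine carbon and the 5-methoxy group) | [Li]OC(N(C)CCN(C)C)c1c([Li])c(OC)c(C)cc1OC | intermediate
8 | lithium (2-iodo-3,6-dimethoxy-4-methylphenyl){[2-(dimethylamino)ethyl](methyl)amino}methanolate | [Li]OC(N(C)CCN(C)C)c1c(I)c(OC)c(C)cc1OC | intermediate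
9 | 2-iodo-3,6-dimethoxy-4-methylbenzaldehyde | COc1cc(C)c(OC)c(I)c1C=O | intermediate
10 | (3S,6E,10E)-1-(9-borabicyclo[3.3.1]nonan-9-yl)-3,7,11,15-tetramethylhexadeca-6,10,14-trien-3-ol (descriptor changed by CIP priority only) | CC(C)=CCC/C(C)=C/CC/C(C)=C/CC[C@@](C)(O)CCB1C2CCCC1CCC2 | intermediate
11 | 2-[(3R,6E,10E)-3-hydroxy-3,7,11,15-tetramethylhexadeca-6,10,14-trien-1-yl]-3,6-dimethoxy-4-methylbenzaldehyde | CC(C)=CCC/C(C)=C/CC/C(C)=C/CC[C@@](C)(O)CCc1c(OC)c(C)cc(OC)c1C=O | intermediate
12 | (3R,6E,10E)-1-[2-(hydroxymethyl)-3,6-dimethoxy-5-methylphenyl]-3,7,11,15-tetramethylhexadeca-6,10,14-trien-3-ol | CC(C)=CCC/C(C)=C/CC/C(C)=C/CC[C@@](C)(O)CCc1c(OC)c(C)cc(OC)c1CO | intermediate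
13 | 2-(hydroxymethyl)-3-[(3R,6E,10E)-3-hydroxy-3,7,11,15-tetramethylhexadeca-6,10,14-trien-1-yl]-5-methylcyclohexa-2,5-diene-1,4-dione | CC(C)=CCC/C(C)=C/CC/C(C)=C/CC[C@@](C)(O)CCC1=C(CO)C(=O)C=C(C)C1=O | intermediate
14 | (2R)-8a-hydroxy-5-(hydroxymethyl)-2,8-dimethyl-2-[(3E,7E)-4,8,12-trimethyltrideca-3,7,11-trien-1-yl]-3,4-dihydro-2H-chromen-6(8aH)-one (8a epimers) | CC(C)=CCC/C(C)=C/CC/C(C)=C/CC[C@]1(C)CCC2=C(CO)C(=O)C=C(C)C2(O)O1 | intermediate
15 | (2R)-5-(hydroxymethyl)-2,8-dimethyl-6-oxo-2-[(3E,7E)-4,8,12-trimethyltrideca-3,7,11-trien-1-yl]-3,4-dihydro-2H,6H-chromen-1-ium | CC(C)=CCC/C(C)=C/CC/C(C)=C/CC[C@]1(C)CCC2=C(CO)C(=O)C=C(C)C2=[O+]1 | intermediate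
16 | (2R)-5-(hydroxymethylidene)-2,8-dimethyl-2-[(3E,7E)-4,8,12-trimethyltrideca-3,7,11-trien-1-yl]-3,4-dihydro-2H-chromen-6(5H)-one | CC(C)=CCC/C(C)=C/CC/C(C)=C/CC[C@]1(C)CCC2=C(O1)C(C)=CC(=O)C2=CO | intermediate
17 | (2R)-6-hydroxy-2,8-dimethyl-2-[(3E,7E)-4,8,12-trimethyltrideca-3,7,11-trien-1-yl]-3,4-dihydro-2H-chromene-5-carbaldehyde | CC(C)=CCC/C(C)=C/CC/C(C)=C/CC[C@]1(C)CCc2c(C=O)c(O)cc(C)c2O1 | target

Total steps: 8. Longest linear sequence: 7 steps (steps 1, 2, 3, 5, 6, 7, 8).

**Steps most likely to fail**

Step 8. The open quinone may enolise through its hydroxymethyl carbon to the formylhydroquinone faster than it forms the hemiketal, and that electron-poor hydroquinone would no longer close. The acid may also start cationic reactions of the alkenes or ionise the tertiary carbinol, eroding configuration. The fallback uses known chemistry and separates ring closure from formylation. It sets out from borane 10 (made from 4 as in step 5) and returns at 17.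
- Suzuki coupling of 10 with purchased 3-bromo-5-methylphenol under the step 5 conditions should give 3-[(3R,6E,10E)-3-hydroxy-3,7,11,15-tetramethylhexadeca-6,10,14-trien-1-yl]-5-methylphenol F1.
- Teuber oxidation with (KSO3)2NO in buffered aqueous acetone at the free para position should give 2-[(3R,6E,10E)-3-hydroxy-3,7,11,15-tetramethylhexadeca-6,10,14-trien-1-yl]-6-methylcyclohexa-2,5-diene-1,4-dione F2.
- Na2S2O4 should reduce it to the hydroquinone 2-[(3R,6E,10E)-3-hydroxy-3,7,11,15-tetramethylhexadeca-6,10,14-trien-1-yl]-6-methylbenzene-1,4-diol F3.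
- Acid-catalysed cyclodehydration (TsOH, toluene, 60 °C) is, to the best of recollection, the reaction reported in the tocopherol series to proceed with retention at the carbinol carbon. It should give (R)-δ-tocotrienol F4.
- Ortho-formylation with MgCl2, Et3N and paraformaldehyde in MeCN at the more reactive 5-position next to the fused ring should give 17.

Step 7. The strongly acidic oxidant may trigger ketalisation and cyclisation in the flask, after which the electron-rich chromanol would be oxidised again, and the alkenes may be attacked on longer contact. The fallback sets out from 12 and returns at 13.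
- Anodic oxidation in KOH–MeOH (Pt anode, undivided cell, 0 °C) should give the quinone bis(dimethyl ketal) (3R,6E,10E)-1-[2-(hydroxymethyl)-3,3,6,6-tetramethoxy-5-methylcyclohexa-1,4-dien-1-yl]-3,7,11,15-tetramethylhexadeca-6,10,14-trien-3-ol F5 without a chemical oxidant.
- Hydrolysis with dilute aqueous acetic acid in THF at 0 °C should release 13.

Step 5. Oxidative addition and transmetalation at the doubly ortho-substituted iodide may be slow, so that protodeboronation or β-hydride elimination of the alkylborane takes over. Residual borane may also reduce the aldehyde early (harmless, since step 6 does the same). The fallback sets out from 4 and 9 and returns at 11.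
- Heck reaction under Jeffery conditions (Pd(OAc)2, Bu4NCl, NaHCO3, DMF, 80 °C) should give the styrene 2-[(1E,3R,6E,10E)-3-hydroxy-3,7,11,15-tetramethylhexadeca-1,6,10,14-tetraen-1-yl]-3,6-dimethoxy-4-methylbenzaldehyde F6. The carbinol carbon has no hydrogen, so elimination can only give this alkene.
- Diimide generated from KO2CN=NCO2K and AcOH in MeOH–pyridine should reduce the disubstituted styrene alkene well before the trisubstituted ones, giving 11.

**Further compounds**
F1 | step 8 | 3-[(3R,6E,10E)-3-hydroxy-3,7,11,15-tetramethylhexadeca-6,10,14-trien-1-yl]-5-methylphenol | CC(C)=CCC/C(C)=C/CC/C(C)=C/CC[C@@](C)(O)CCc1cc(C)cc(O)c1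
F2 | step 8 | 2-[(3R,6E,10E)-3-hydroxy-3,7,11,15-tetramethylhexadeca-6,10,14-trien-1-yl]-6-methylcyclohexa-2,5-diene-1,4-dione | CC(C)=CCC/C(C)=C/CC/C(C)=C/CC[C@@](C)(O)CCC1=CC(=O)C=C(C)C1=O
F3 | step 8 | 2-[(3R,6E,10E)-3-hydroxy-3,7,11,15-tetramethylhexadeca-6,10,14-trien-1-yl]-6-methylbenzene-1,4-diol | CC(C)=CCC/C(C)=C/CC/C(C)=C/CC[C@@](C)(O)CCc1cc(O)cc(C)c1O
F4 | step 8 | (2R)-2,8-dimethyl-2-[(3E,7E)-4,8,12-trimethyltrideca-3,7,11-trien-1-yl]-3,4-dihydro-2H-chromen-6-ol [(R)-δ-tocotrienol] | CC(C)=CCC/C(C)=C/CC/C(C)=C/CC[C@]1(C)CCc2cc(O)cc(C)c2O1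
F5 | step 7 | (3R,6E,10E)-1-[2-(hydroxymethyl)-3,3,6,6-tetramethoxy-5-methylcyclohexa-1,4-dien-1-yl]-3,7,11,15-tetramethylhexadeca-6,10,14-trien-3-ol | CC(C)=CCC/C(C)=C/CC/C(C)=C/CC[C@@](C)(O)CCC1=C(CO)C(OC)(OC)C=C(C)C1(OC)OC
F6 | step 5 | 2-[(1E,3R,6E,10E)-3-hydroxy-3,7,11,15-tetramethylhexadeca-1,6,10,14-tetraen-1-yl]-3,6-dimethoxy-4-methylbenzaldehyde | CC(C)=CCC/C(C)=C/CC/C(C)=C/CC[C@@](C)(O)/C=C/c1c(OC)c(C)cc(OC)c1C=O
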